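**Plan** (attenol numbering: C1 = CH2OH, C3=C4 the Z-alkene, C6 carbinol, C7/C8 the ring CH–O/CH–Me, C11 spiro carbon, C14 the THF CH–O, C16 carbinol, C20=C21 vinyl)
- Retrosynthesis: remove two silyl ethers, then cut the tetrahydropyran at C10–C11 and at O–C7 together, giving γ-lactone 8 (C11–C21) and cis-epoxy iodide 20 (C1–C10).
- Enabling feature: spiro C11 is the acyl carbon of the five-membered ring, and the pyran O–C7 bond is threo to the free C6–OH, so these two C–O bonds are a cis-6,7-epoxide opened at C7 by the C11 hemiketal oxygen.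
- Ring order: the THF ring is made first as the lactone (step 1); the THP ring closes last (step 12).
- Lactone 8: two reagent-controlled allylborations set C14 and C16 (14,16-anti); the allyl group is extended to pent-4-enyl by hydroboration/Suzuki vinylation.
- Iodide 20: C6 from (R)-glyceraldehyde acetonide; anti-crotylboration sets C7/C8; mesylate closure gives the cis-epoxide (inversion at C7); alkynylation and Lindlar give the 3Z-alkene.
- Union: inversion at C7 again on epoxide opening gives 7R; C11 is set thermodynamically (anomeric); fluoride deprotection ends the route.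

Key step: step 12

Remark: the tartrate-modified (E)-crotylboronate of step 6 is taken as a stock reagent made beforehand from trans-2-butene, n-BuLi/KOt-Bu, B(Oi-Pr)3 and D-(−)-diisopropyl tartrate; 1, 9, 14 and both B-allyldiisopinocampheylboranes are purchased.

**Step 1**
Reactants: 1 methyl 4-oxobutanoate
Product: 3 (5S)-5-(prop-2-en-1-yl)oxolan-2-one, via hydroxy ester 2 (not isolated)
Conditions: (+)-Ipc2B(allyl) (from (−)-α-pinene), Et2O, −78 °C; 30% H2O2, pH 7 buffer, MeOH, 0 °C → rt; TsOH (cat.), CH2Cl2, rt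
Reagents that add atoms: (+)-B-allyldiisopinocampheylborane, C=CCB([C@H]1C[C@H]2C[C@@H]([C@@H]1C)C2(C)C)[C@H]1C[C@H]2C[C@@H]([C@@H]1C)C2(C)C
Why: Brown asymmetric allylboration through a chair transition state should deliver allyl to the Re face of the aldehyde under control of the isopinocampheyl groups (C14 = S), and the γ-hydroxy ester then lactonises under acid.

**Step 2**
Reactants: 3 (5S)-5-(prop-2-en-1-yl)oxolan-2-one
Product: 4 2-[(2S)-5-oxooxolan-2-yl]acetaldehyde
Conditions: O3, CH2Cl2, −78 °C; PPh3, −78 °C → rt; used crude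
Reagents that add atoms: ozone, O=[O+][O-]
Why: Ozonolysis with reductive work-up cleaves the only C=C bond without touching the lactone or C14, and the β-acyloxy aldehyde is used crude to avoid β-elimination.

**Step 3**
Reactants: 4 2-[(2S)-5-oxooxolan-2-yl]acetaldehyde
Product: 5 (5S)-5-[(2S)-2-hydroxypent-4-en-1-yl]oxolan-2-one
Conditions: (−)-Ipc2B(allyl) (from (+)-α-pinene), Et2O, −78 °C; 30% H2O2, pH 7 buffer, MeOH, 0 °C → rt
Reagents that add atoms: (−)-B-allyldiisopinocampheylborane, C=CCB([C@@H]1C[C@@H]2C[C@H]([C@H]1C)C2(C)C)[C@@H]1C[C@@H]2C[C@H]([C@H]1C)C2(C)C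
Why: A second Brown allylboration with the antipodal reagent should add to the Si face under reagent control (the β-acyloxy centre gives little 1,3-induction) and set C16 = S, the 14,16-anti relation.

**Step 4**
Reactants: 5 (5S)-5-[(2S)-2-hydroxypent-4-en-1-yl]oxolan-2-one
Product: 6 (5S)-5-[(2S)-2-(tert-butyldimethylsilyloxy)pent-4-en-1-yl]oxolan-2-one
Conditions: TBSCl, imidazole, DMF, rt
Reagents that add atoms: tert-butyldimethylsilyl chloride, CC(C)(C)[Si](C)(C)Cl
Why: Standard silylation of a secondary alcohol leaves the lactone untouched and masks C16–OH against the organolithium of step 12.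

**Step 5**
Reactants: 6 (5S)-5-[(2S)-2-(tert-butyldimethylsilyloxy)pent-4-en-1-yl]oxolan-2-one
Product: 8 (5S)-5-[(2S)-2-(tert-butyldimethylsilyloxy)hept-6-en-1-yl]oxolan-2-one, via alkyl-9-BBN adduct 7 (not isolated)
Conditions: 9-BBN, THF, rt; vinyl bromide (1 M in THF), Pd(dppf)Cl2 (5 mol%), K3PO4 (aq), DMF, rt → 40 °C
Reagents that add atoms: vinyl bromide, C=CBr
Why: Anti-Markovnikov hydroboration of the terminal alkene followed by B-alkyl Suzuki–Miyaura coupling with vinyl bromide extends allyl to pent-4-enyl, the phosphate base sparing the γ-lactone and no stereocentre being touched.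

**Step 6**
Reactants: 9 (4R)-2,2-dimethyl-1,3-dioxolane-4-carbaldehyde
Product: 10 (1R,2R)-1-[(4R)-2,2-dimethyl-1,3-dioxolan-4-yl]-2-methylbut-3-en-1-ol
Conditions: (S,S)-diisopropyl tartrate (E)-crotylboronate, 4 Å MS, toluene, −78 °C; aqueous work-up
Reagents that add atoms: diisopropyl (4S,5S)-2-[(E)-but-2-en-1-yl]-1,3,2-dioxaborolane-4,5-dicarboxylate, C/C=C/CB1O[C@H](C(=O)OC(C)C)[C@@H](C(=O)OC(C)C)O1
Why: In this Roush crotylboration the E-geometry should give the 7,8-anti relation through the chair transition state, while the (S,S)-tartrate directs attack to the Re face against the weak Felkin bias of the aldehyde, giving the 6,7-syn (threo) adduct with C6 from the chiral pool.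

**Step 7**
Reactants: 10 (1R,2R)-1-[(4R)-2,2-dimethyl-1,3-dioxolan-4-yl]-2-methylbut-3-en-1-ol
Product: 11 (1R,2R)-1-[(4R)-2,2-dimethyl-1,3-dioxolan-4-yl]-2-methylbut-3-en-1-yl methanesulfonate
Conditions: MsCl, Et3N, CH2Cl2, 0 °C
Reagents that add atoms: methanesulfonyl chloride, CS(=O)(=O)Cl
Why: Mesylation with retention turns the C7 oxygen into the leaving group for epoxide closure.

**Step 8**
Reactants: 11 (1R,2R)-1-[(4R)-2,2-dimethyl-1,3-dioxolan-4-yl]-2-methylbut-3-en-1-yl methanesulfonate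
Product: 13 [(2R,3S)-3-[(2R)-but-3-en-2-yl]oxiran-2-yl]methanol, via diol mesylate 12 (not isolated)
Conditions: AcOH/H2O (4:1), 40 °C; evaporate; K2CO3, MeOH, 0 °C
Reagents that add atoms: none
Why: Acetonide hydrolysis followed by 3-exo-tet Williamson closure (C6–O attacks C7 with inversion) should convert the threo diol monomesylate stereospecifically into the cis-epoxide, since the primary alkoxide could only close a four-membered ring.

**Step 9**
Reactants: 13 [(2R,3S)-3-[(2R)-but-3-en-2-yl]oxiran-2-yl]methanol; 14 tert-butyl(but-3-yn-1-yloxy)dimethylsilane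
Product: 17 tert-butyl({5-[(2R,3S)-3-[(2R)-but-3-en-2-yl]oxiran-2-yl]pent-3-yn-1-yl}oxy)dimethylsilane, via epoxy triflate 15 (not isolated), via lithium acetylide 16 (not isolated)
Conditions: 13, Tf2O, 2,6-lutidine, CH2Cl2, −78 °C, cold wash; crude triflate added to 14/n-BuLi, THF–DMPU, −78 → −30 °C
Reagents that add atoms: none
Why: SN2 alkylation of a lithium acetylide at the primary CH2–OTf carbon of an epoxy triflate is far faster than epoxide opening at low temperature and joins C4–C5 without touching a stereocentre.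

**Step 10**
Reactants: 17 tert-butyl({5-[(2R,3S)-3-[(2R)-but-3-en-2-yl]oxiran-2-yl]pent-3-yn-1-yl}oxy)dimethylsilane
Product: 18 tert-butyl({(3Z)-5-[(2R,3S)-3-[(2R)-but-3-en-2-yl]oxiran-2-yl]pent-3-en-1-yl}oxy)dimethylsilane
Conditions: H2 (1 atm), Lindlar catalyst, quinoline, EtOAc, rt, stopped at 1 equiv uptake
Reagents that add atoms: none
Why: Lindlar semihydrogenation adds H2 syn to the alkyne to give the 3Z-alkene, with quinoline poisoning and uptake control protecting the vinyl group and the epoxide.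

**Step 11**
Reactants: 18 tert-butyl({(3Z)-5-[(2R,3S)-3-[(2R)-but-3-en-2-yl]oxiran-2-yl]pent-3-en-1-yl}oxy)dimethylsilane
Product: 20 tert-butyl({(3Z)-5-[(2R,3S)-3-[(2R)-4-iodobutan-2-yl]oxiran-2-yl]pent-3-en-1-yl}oxy)dimethylsilane, via alkyl-9-BBN adduct 19 (not isolated)
Conditions: 9-BBN, THF, 0 °C → rt; I2, NaOMe, MeOH, 0 °C
Reagents that add atoms: iodine, II
Why: 9-BBN should hydroborate the monosubstituted vinyl group much faster than the cis-disubstituted alkene and ignore the epoxide, and base-induced iodinolysis of the primary B–C bond (Brown hydroboration–iodination) gives the iodide without passing through a free 4,5-epoxy alcohol.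

**Step 12**
Reactants: 20 tert-butyl({(3Z)-5-[(2R,3S)-3-[(2R)-4-iodobutan-2-yl]oxiran-2-yl]pent-3-en-1-yl}oxy)dimethylsilane; 8 (5S)-5-[(2S)-2-(tert-butyldimethylsilyloxy)hept-6-en-1-yl]oxolan-2-one
Product: 23 1,16-di-O-TBS-attenol A, via alkyllithium 21 (not isolated), via lactol 22 (not isolated)
Conditions: 20 (1.2 equiv), t-BuLi (2.0 equiv per 20), Et2O–pentane, −78 °C, 10 min; 8 in Et2O, −78 °C; AcOH (1.1 equiv), −78 °C, aq. NaHCO3 wash (LiI removed), crude lactol not purified; CSA (0.1 equiv), CH2Cl2, 0 °C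
Reagents that add atoms: none
Why: Iodine–lithium exchange turns 20 into primary alkyllithium 21, which adds once to the lactone carbonyl C11 of 8 (C10–C11 bond) because the tetrahedral lithium lactolate is stable at −78 °C; after protonation to lactol 22, catalytic acid lets the hemiketal oxygen on C11 open the cis-epoxide at C7 (O–C7 bond) and release the C6 hydroxyl. The closest known reaction types are acylation of organolithiums by γ-lactones to give lactols, the usual entry to spiroketals, and acid-catalysed opening of epoxides by hemiketal oxygens as in keto-epoxide cyclisations to bicyclic and spiro ketals. Only the tetrahydropyran ring closes, 6-exo-tet at C7 (7-endo attack at C6 is disfavoured), while the tetrahydrofuran ring is carried over from the lactone through the lactol ring–chain tautomers. C7 is set by stereospecific SN2 inversion of the epoxide carbon (7S epoxide to 7R ether, C6 unchanged), and spiro C11 by thermodynamic control under the acid, the 11S epimer placing the THF oxygen axial on the THP chair (anomeric effect) with the C8 methyl and C7 side chain equatorial. The step needs exchange and acyl addition to outrun attack of the carbanion on its own epoxide, which the low temperature, the four-membered transition state that attack would require and the cis-disubstituted, β-branched epoxide should secure, and it needs exo over endo opening, which ring size secures.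

**Step 13**
Reactants: 23 1,16-di-O-TBS-attenol A
Product: 24 attenol A
Conditions: TBAF, THF, 0 °C → rt
Reagents that add atoms: none
Why: Fluoride desilylation removes both TBS ethers under non-acidic conditions, so the spiroketal, the free C6 hydroxyl and both alkenes are not disturbed.

**Compound list**
1 | methyl 4-oxobutanoate | COC(=O)CCC=O | starting material
2 | methyl (4S)-4-hydroxyhept-6-enoate | C=CC[C@@H](O)CCC(=O)OC | intermediate
3 | (5S)-5-(prop-2-en-1-yl)oxolan-2-one | C=CC[C@@H]1CCC(=O)O1 | intermediate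
4 | 2-[(2S)-5-oxooxolan-2-yl]acetaldehyde | O=CC[C@@H]1CCC(=O)O1 | intermediate
5 | (5S)-5-[(2S)-2-hydroxypent-4-en-1-yl]oxolan-2-one | C=CC[C@H](O)C[C@@H]1CCC(=O)O1 | intermediate
6 | (5S)-5-[(2S)-2-(tert-butyldimethylsilyloxy)pent-4-en-1-yl]oxolan-2-one | C=CC[C@H](O[Si](C)(C)C(C)(C)C)C[C@@H]1CCC(=O)O1 | intermediate
7 | 9-{(4S)-4-(tert-butyldimethylsilyloxy)-5-[(2S)-5-oxooxolan-2-yl]pentyl}-9-borabicyclo[3.3.1]nonane | C1CCC2CCCC1B2CCC[C@H](O[Si](C)(C)C(C)(C)C)C[C@@H]1CCC(=O)O1 | intermediate
8 | (5S)-5-[(2S)-2-(tert-butyldimethylsilyloxy)hept-6-en-1-yl]oxolan-2-one | C=CCCC[C@H](O[Si](C)(C)C(C)(C)C)C[C@@H]1CCC(=O)O1 | intermediate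
9 | (4R)-2,2-dimethyl-1,3-dioxolane-4-carbaldehyde | O=C[C@H]1COC(C)(C)O1 | starting material
10 | (1R,2R)-1-[(4R)-2,2-dimethyl-1,3-dioxolan-4-yl]-2-methylbut-3-en-1-ol | C=C[C@@H](C)[C@@H](O)[C@H]1COC(C)(C)O1 | intermediate
11 | (1R,2R)-1-[(4R)-2,2-dimethyl-1,3-dioxolan-4-yl]-2-methylbut-3-en-1-yl methanesulfonate | C=C[C@@H](C)[C@@H](OS(C)(=O)=O)[C@H]1COC(C)(C)O1 | intermediate
12 | (2R,3R,4R)-1,2-dihydroxy-4-methylhex-5-en-3-yl methanesulfonate | C=C[C@@H](C)[C@@H](OS(C)(=O)=O)[C@H](O)CO | intermediate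
13 | [(2R,3S)-3-[(2R)-but-3-en-2-yl]oxiran-2-yl]methanol | C=C[C@@H](C)[C@@H]1O[C@@H]1CO | intermediate
14 | tert-butyl(but-3-yn-1-yloxy)dimethylsilane | C#CCCO[Si](C)(C)C(C)(C)C | starting material
15 | [(2R,3S)-3-[(2R)-but-3-en-2-yl]oxiran-2-yl]methyl trifluoromethanesulfonate | C=C[C@@H](C)[C@@H]1O[C@@H]1COS(=O)(=O)C(F)(F)F | intermediate
16 | lithium 4-(tert-butyldimethylsilyloxy)but-1-yn-1-ide | [Li]C#CCCO[Si](C)(C)C(C)(C)C | intermediate
17 | tert-butyl({5-[(2R,3S)-3-[(2R)-but-3-en-2-yl]oxiran-2-yl]pent-3-yn-1-yl}oxy)dimethylsilane | C=C[C@@H](C)[C@@H]1O[C@@H]1CC#CCCO[Si](C)(C)C(C)(C)C | intermediate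
18 | tert-butyl({(3Z)-5-[(2R,3S)-3-[(2R)-but-3-en-2-yl]oxiran-2-yl]pent-3-en-1-yl}oxy)dimethylsilane | C=C[C@@H](C)[C@@H]1O[C@@H]1C/C=C\CCO[Si](C)(C)C(C)(C)C | intermediate
19 | 9-{(3R)-3-[(2S,3R)-3-[(2Z)-5-(tert-butyldimethylsilyloxy)pent-2-en-1-yl]oxiran-2-yl]butyl}-9-borabicyclo[3.3.1]nonane | C1CCC2CCCC1B2CC[C@@H](C)[C@@H]1O[C@@H]1C/C=C\CCO[Si](C)(C)C(C)(C)C | intermediate
20 | tert-butyl({(3Z)-5-[(2R,3S)-3-[(2R)-4-iodobutan-2-yl]oxiran-2-yl]pent-3-en-1-yl}oxy)dimethylsilane | ICC[C@@H](C)[C@@H]1O[C@@H]1C/C=C\CCO[Si](C)(C)C(C)(C)C | intermediate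
21 | {(3R)-3-[(2S,3R)-3-[(2Z)-5-(tert-butyldimethylsilyloxy)pent-2-en-1-yl]oxiran-2-yl]butyl}lithium | [Li]CC[C@@H](C)[C@@H]1O[C@@H]1C/C=C\CCO[Si](C)(C)C(C)(C)C | intermediate
22 | (5S)-5-[(2S)-2-(tert-butyldimethylsilyloxy)hept-6-en-1-yl]-2-{(3R)-3-[(2S,3R)-3-[(2Z)-5-(tert-butyldimethylsilyloxy)pent-2-en-1-yl]oxiran-2-yl]butyl}oxolan-2-ol (anomers, in equilibrium with the open hydroxy ketone) | C=CCCC[C@H](O[Si](C)(C)C(C)(C)C)C[C@@H]1CCC(O)(CC[C@@H](C)[C@@H]2O[C@@H]2C/C=C\CCO[Si](C)(C)C(C)(C)C)O1 | intermediate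
23 | 1,16-di-O-TBS-attenol A: (1R,3Z)-6-(tert-butyldimethylsilyloxy)-1-{(2S,5S,7R,8R)-2-[(2S)-2-(tert-butyldimethylsilyloxy)hept-6-en-1-yl]-8-methyl-1,6-dioxaspiro[4.5]decan-7-yl}hex-3-en-1-ol | C=CCCC[C@H](O[Si](C)(C)C(C)(C)C)C[C@@H]1CC[C@@]2(CC[C@@H](C)[C@H]([C@H](O)C/C=C\CCO[Si](C)(C)C(C)(C)C)O2)O1 | intermediate
24 | attenol A: (3Z,6R)-6-{(2S,5S,7R,8R)-2-[(2S)-2-hydroxyhept-6-en-1-yl]-8-methyl-1,6-dioxaspiro[4.5]decan-7-yl}hex-3-ene-1,6-diol | C=CCCC[C@H](O)C[C@@H]1CC[C@@]2(CC[C@@H](C)[C@H]([C@H](O)C/C=C\CCO)O2)O1 | target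

**Step count**
Total: 13 steps. Longest linear sequence: 8 steps (9 → 24, steps 6–13); the lactone branch (steps 1–5) joins at step 12.

**Steps most likely to fail**

1. Step 12. The carbanion may attack its own epoxide (4-exo) or be protonated before acylation; residual iodide may open the epoxide under acid; prolonged acid may equilibrate the product towards the bicyclic ketal that uses the C6 hydroxyl. Fallback, setting out from 8 and 20 and returning at 23: lactone 8 is opened with LiOH (THF/H2O), the hydroxy carboxylate is silylated with TESCl/imidazole and the silyl ester is cleaved on mild aqueous K2CO3 work-up to give (4S,6S)-6-(tert-butyldimethylsilyloxy)-4-(triethylsilyloxy)undec-10-enoic acid F1. Activation with 2,2'-dipyridyl disulfide/PPh3 gives the S-pyridin-2-yl thioester F2. Nickel-catalysed cross-electrophile coupling of F2 with iodide 20 (NiCl2·dme, 4,4'-di-tert-butyl-2,2'-bipyridine, Zn, DMA) forms the C10–C11 bond without a free carbanion and gives the epoxy ketone F3. Selective removal of the TES group (HF·pyridine/pyridine, THF, 0 °C) and then CSA (cat.) in CH2Cl2 lets the C14 hydroxyl close the hemiketal, which opens the epoxide at C7 as in step 12 to give 23.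

2. Step 6. Facial selectivity may be poor because the reagent has to override the Felkin preference of the α-alkoxy aldehyde, so the 6,7-anti diastereomer may contaminate 10. Fallback, setting out from 9 and returning at 10: addition of commercial (Z)-crotylboronic acid pinacol ester to 9 (toluene, −78 °C → rt), where reagent geometry and the Felkin bias act together, gives the 7,8-syn-6,7-anti alcohol (1S,2R)-1-[(4R)-2,2-dimethyl-1,3-dioxolan-4-yl]-2-methylbut-3-en-1-ol F4. Mitsunobu inversion at the carbinol carbon (4-nitrobenzoic acid, PPh3, DIAD, toluene) gives the (1R,2R)-4-nitrobenzoate F5, and methanolysis (K2CO3, MeOH) gives 10.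

3. Step 11. Electrophilic iodine may attack the Z-alkene, or a ring B–C bond of the borane may be cleaved in place of the primary one. Fallback, setting out from 18 (through borane 19) and returning at 20: oxidative work-up of 19 with NaBO3·4H2O (THF/H2O) gives the primary alcohol (3R)-3-[(2S,3R)-3-[(2Z)-5-(tert-butyldimethylsilyloxy)pent-2-en-1-yl]oxiran-2-yl]butan-1-ol F6, kept free of acid to prevent 5-exo opening of the epoxide. Appel iodination (PPh3, I2, imidazole, CH2Cl2, 0 °C) converts F6 into 20.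

**Further compounds**
F1 | step 12 | (4S,6S)-6-(tert-butyldimethylsilyloxy)-4-(triethylsilyloxy)undec-10-enoic acid | C=CCCC[C@H](O[Si](C)(C)C(C)(C)C)C[C@H](CCC(=O)O)O[Si](CC)(CC)CC
F2 | step 12 | S-pyridin-2-yl (4S,6S)-6-(tert-butyldimethylsilyloxy)-4-(triethylsilyloxy)undec-10-enethioate | C=CCCC[C@H](O[Si](C)(C)C(C)(C)C)C[C@H](CCC(=O)Sc1ccccn1)O[Si](CC)(CC)CC
F3 | step 12 | (7S,9S)-9-(tert-butyldimethylsilyloxy)-1-[(2S,3R)-3-[(2Z)-5-(tert-butyldimethylsilyloxy)pent-2-en-1-yl]oxiran-2-yl]-1-methyl-7-(triethylsilyloxy)tetradec-13-en-4-one, (R) at the methyl-bearing carbon | C=CCCC[C@H](O[Si](C)(C)C(C)(C)C)C[C@H](CCC(=O)CC[C@@H](C)[C@@H]1O[C@@H]1C/C=C\CCO[Si](C)(C)C(C)(C)C)O[Si](CC)(CC)CC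
F4 | step 6 | (1S,2R)-1-[(4R)-2,2-dimethyl-1,3-dioxolan-4-yl]-2-methylbut-3-en-1-ol | C=C[C@@H](C)[C@H](O)[C@H]1COC(C)(C)O1
F5 | step 6 | (1R,2R)-1-[(4R)-2,2-dimethyl-1,3-dioxolan-4-yl]-2-methylbut-3-en-1-yl 4-nitrobenzoate | C=C[C@@H](C)[C@@H](OC(=O)c1ccc(cc1)[N+](=O)[O-])[C@H]1COC(C)(C)O1
F6 | step 11 | (3R)-3-[(2S,3R)-3-[(2Z)-5-(tert-butyldimethylsilyloxy)pent-2-en-1-yl]oxiran-2-yl]butan-1-ol | OCC[C@@H](C)[C@@H]1O[C@@H]1C/C=C\CCO[Si](C)(C)C(C)(C)C
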